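**Retrosynthetic overview**
- Ring C is opened at O1–C2 to a 2'-hydroxychalcone (oxidative cyclization), which is split at the enone C=C into a ring A acetophenone and a ring B aldehyde (Claisen–Schmidt).
- The strategy rests on ring B: its four contiguous oxygen-bearing carbons C2', C3', C4' and C5' are the four carbons of squaric acid, and C1' and C6' (with the exocyclic carbon that becomes flavone C2) come from a 2-substituted vinyl group.
- Key disconnection: the C5'–C6' bond, formed by 6π closure of a dienylketene released by 4π opening of a 4-alkenyl-4-hydroxycyclobutenone (dibenzyl squarate plus a 2-lithioallyl silyl ether).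
- C3' and C4' both come out as benzyl ethers; they are told apart at the aldehyde stage by debenzylation, benzylation of the more acidic 4'-OH (para to CHO) and methylation of 3'-OH.
- Ring order: ring B (step 4), then ring C (step 13); ring A is bought as phloroacetophenone.

Key step: step 4

Assumption: the target has no stereocenter; the carbinol carbon of the cyclobutenone and the transient aldol and flavanone centers are racemic and are all destroyed, so racemic material is used throughout.

**Route**

Step 1
Reactants: 1 squaric acid; 2 benzyl alcohol (two molecules are incorporated)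
Product: 3 dibenzyl squarate (3,4-bis(benzyloxy)cyclobut-3-ene-1,2-dione)
Conditions: BnOH (2.5 equiv), toluene, reflux, Dean–Stark
Reagents that add atoms: benzyl alcohol (second molecule of 2), OCc1ccccc1
Why: Squaric acid is a strong vinylogous acid and should catalyze its own double esterification with two molecules of benzyl alcohol on azeotropic removal of water (Fischer-type esterification), as for other dialkyl squarates.

Step 2
Reactants: 4 2-bromoallyl alcohol (2-bromoprop-2-en-1-ol)
Product: 5 [(2-bromoprop-2-en-1-yl)oxy](tert-butyl)dimethylsilane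
Conditions: TBSCl, imidazole, CH2Cl2, 0 °C to rt
Reagents that add atoms: tert-butyldimethylsilyl chloride, CC(C)(C)[Si](C)(C)Cl
Why: Standard imidazole-promoted silylation of a primary alcohol.

Step 3
Reactants: 5 [(2-bromoprop-2-en-1-yl)oxy](tert-butyl)dimethylsilane; 3 dibenzyl squarate
Product: 7 2,3-bis(benzyloxy)-4-[3-(tert-butyldimethylsilyloxy)prop-1-en-2-yl]-4-hydroxycyclobut-2-en-1-one (racemic), via vinyllithium 6 (not isolated)
Conditions: 5 (1.2 equiv), t-BuLi (2.4 equiv), Et2O, −78 °C; cannulate into 3, THF, −78 °C; aq NH4Cl at −78 °C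
Reagents that add atoms: none
Why: Bromine–lithium exchange followed by 1,2-addition of the vinyllithium to one of the two equivalent squarate carbonyls, held at −78 °C so that silyl migration in 6 and a second addition should not compete; the carbinol center forms as a racemate and is erased in step 4.

Step 4
Reactants: 7 2,3-bis(benzyloxy)-4-[3-(tert-butyldimethylsilyloxy)prop-1-en-2-yl]-4-hydroxycyclobut-2-en-1-one
Product: 10 2,3-bis(benzyloxy)-5-[(tert-butyldimethylsilyloxy)methyl]benzene-1,4-diol, via dienylketene 8 (not isolated), via cyclohexadienone 9 (not isolated)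
Conditions: degassed p-xylene (0.02 M), 138 °C, Ar; concentrated under Ar and used at once
Reagents that add atoms: none
Why: Thermal conrotatory 4π opening of the cyclobutenone C1–C4 bond should give dienylketene 8, in which the hydroxyl on the former carbinol carbon (future C2') has rotated outward and the propenyl group has turned inward, next to the ketene. The ketene carbon (future C5') then bonds to the terminal CH2 (future C6') in a thermal 6π electrocyclization that closes ring B as a six-membered carbocycle, and enolization of dienone 9 gives the aromatic hydroquinone. This is the Moore–Liebeskind ring expansion of squarate-derived 4-alkenyl-4-hydroxycyclobutenones to 2,3-dialkoxyhydroquinones, applied here to a benzyl ester and a silyloxymethyl-substituted vinyl group. No stereocenter is formed, and the racemic carbinol center disappears on aromatization. The selectivity required is torquoselectivity in the ring opening, which the strong outward preference of an oxygen donor on C4 secures; exclusion of air keeps the electron-rich hydroquinone from oxidizing to the quinone.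

Step 5
Reactants: 10 2,3-bis(benzyloxy)-5-[(tert-butyldimethylsilyloxy)methyl]benzene-1,4-diol
Product: 11 {[3,4-bis(benzyloxy)-2,5-dimethoxyphenyl]methoxy}(tert-butyl)dimethylsilane
Conditions: MeI (excess), K2CO3, degassed DMF, rt, Ar
Reagents that add atoms: iodomethane, CI
Why: Williamson methylation of both phenols fixes the 2'- and 5'-methoxy groups; benzyl and silyl ethers are inert to carbonate base.

Step 6
Reactants: 11 {[3,4-bis(benzyloxy)-2,5-dimethoxyphenyl]methoxy}(tert-butyl)dimethylsilane
Product: 12 [3,4-bis(benzyloxy)-2,5-dimethoxyphenyl]methanol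
Conditions: TBAF, THF, 0 °C to rt; H2O work-up
Reagents that add atoms: none
Why: Fluoride cleavage of a primary silyl ether, without the acid that could ionize the electron-rich benzylic position.

Step 7
Reactants: 12 [3,4-bis(benzyloxy)-2,5-dimethoxyphenyl]methanol
Product: 13 3,4-bis(benzyloxy)-2,5-dimethoxybenzaldehyde
Conditions: activated MnO2 (excess), CH2Cl2, rt
Reagents that add atoms: none
Why: MnO2 oxidizes benzylic alcohols selectively to aldehydes without over-oxidation.

Step 8
Reactants: 13 3,4-bis(benzyloxy)-2,5-dimethoxybenzaldehyde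
Product: 14 3,4-dihydroxy-2,5-dimethoxybenzaldehyde
Conditions: H2 (1 atm), 10% Pd/C, EtOAc, rt, stopped when both benzyl groups are gone
Reagents that add atoms: none
Why: Hydrogenolysis of aryl benzyl ethers is faster than reduction of an electron-rich aryl aldehyde in a neutral aprotic solvent at 1 atm.

Step 9
Reactants: 14 3,4-dihydroxy-2,5-dimethoxybenzaldehyde
Product: 15 4-(benzyloxy)-3-hydroxy-2,5-dimethoxybenzaldehyde
Conditions: BnBr (1.0 equiv), NaHCO3, NaI (cat.), DMF, 40 °C
Reagents that add atoms: benzyl bromide, BrCc1ccccc1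
Why: Only the 4-hydroxyl, para to the formyl group and therefore the more acidic, is ionized by hydrogen carbonate and alkylated, as in the 4-O-selective benzylation of 3,4-dihydroxybenzaldehyde.

Step 10
Reactants: 15 4-(benzyloxy)-3-hydroxy-2,5-dimethoxybenzaldehyde
Product: 16 4-(benzyloxy)-2,3,5-trimethoxybenzaldehyde
Conditions: MeI, K2CO3, DMF, rt
Reagents that add atoms: iodomethane, CI
Why: Williamson methylation of the remaining phenol completes the ring B oxygenation pattern.

Step 11
Reactants: 17 2,4,6-trihydroxyacetophenone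
Product: 18 1-[2,4-bis(benzyloxy)-6-hydroxyphenyl]ethan-1-one
Conditions: BnBr (2.1 equiv), K2CO3, DMF, rt
Reagents that add atoms: benzyl bromide, BrCc1ccccc1
Why: Williamson benzylation stops at the bis-ether because the last ortho hydroxyl is hydrogen-bonded to the ketone and is much less nucleophilic.

Step 12
Reactants: 16 4-(benzyloxy)-2,3,5-trimethoxybenzaldehyde; 18 1-[2,4-bis(benzyloxy)-6-hydroxyphenyl]ethan-1-one
Product: 20 (E)-1-[2,4-bis(benzyloxy)-6-hydroxyphenyl]-3-[4-(benzyloxy)-2,3,5-trimethoxyphenyl]prop-2-en-1-one, via aldol adduct 19 (not isolated)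
Conditions: KOH (50% aq), EtOH/THF, rt; dilute HCl work-up
Reagents that add atoms: none
Why: Claisen–Schmidt condensation of a methyl ketone with a non-enolizable aldehyde; E1cB dehydration of the aldol gives the conjugated E-enone as the thermodynamic product.

Step 13
Reactants: 20 (E)-1-[2,4-bis(benzyloxy)-6-hydroxyphenyl]-3-[4-(benzyloxy)-2,3,5-trimethoxyphenyl]prop-2-en-1-one
Product: 22 5,7-bis(benzyloxy)-2-[4-(benzyloxy)-2,3,5-trimethoxyphenyl]-4H-chromen-4-one, via flavanone 21 (not isolated)
Conditions: I2 (0.1 equiv), DMSO, 130 °C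
Reagents that add atoms: none
Why: Iodine/DMSO oxidative cyclization of a 2'-hydroxychalcone: 6-endo oxa-Michael closure forms ring C, then α-iodination and loss of HI give the flavone while DMSO reoxidizes HI to I2.

Step 14
Reactants: 22 5,7-bis(benzyloxy)-2-[4-(benzyloxy)-2,3,5-trimethoxyphenyl]-4H-chromen-4-one
Product: 23 5,7,4'-trihydroxy-2',3',5'-trimethoxyflavone
Conditions: H2 (1 atm), 10% Pd/C, THF/MeOH, rt
Reagents that add atoms: none
Why: Hydrogenolysis removes the three aryl benzyl ethers; the chromone double bond and the methyl ethers are not touched under these conditions.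

**Compound list**

1 | squaric acid (3,4-dihydroxycyclobut-3-ene-1,2-dione) | OC1=C(O)C(=O)C1=O | starting material
2 | benzyl alcohol | OCc1ccccc1 | starting material
3 | dibenzyl squarate (3,4-bis(benzyloxy)cyclobut-3-ene-1,2-dione) | O=C1C(=O)C(OCc2ccccc2)=C1OCc1ccccc1 | intermediate
4 | 2-bromoallyl alcohol (2-bromoprop-2-en-1-ol) | OCC(Br)=C | starting material
5 | [(2-bromoprop-2-en-1-yl)oxy](tert-butyl)dimethylsilane | C=C(Br)CO[Si](C)(C)C(C)(C)C | intermediate
6 | [3-(tert-butyldimethylsilyloxy)prop-1-en-2-yl]lithium (formed in the flask) | [Li]C(=C)CO[Si](C)(C)C(C)(C)C | intermediate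
7 | 2,3-bis(benzyloxy)-4-[3-(tert-butyldimethylsilyloxy)prop-1-en-2-yl]-4-hydroxycyclobut-2-en-1-one (racemic) | C=C(CO[Si](C)(C)C(C)(C)C)C1(O)C(=O)C(OCc2ccccc2)=C1OCc1ccccc1 | intermediate
8 | (3Z)-2,3-bis(benzyloxy)-5-[(tert-butyldimethylsilyloxy)methyl]-4-hydroxyhexa-1,3,5-trien-1-one (dienylketene, formed in the flask) | O=C=C(OCc1ccccc1)/C(OCc1ccccc1)=C(/O)C(=C)CO[Si](C)(C)C(C)(C)C | intermediate
9 | 2,3-bis(benzyloxy)-5-[(tert-butyldimethylsilyloxy)methyl]-4-hydroxycyclohexa-2,4-dien-1-one (formed in the flask) | O=C1CC(CO[Si](C)(C)C(C)(C)C)=C(O)C(OCc2ccccc2)=C1OCc1ccccc1 | intermediate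
10 | 2,3-bis(benzyloxy)-5-[(tert-butyldimethylsilyloxy)methyl]benzene-1,4-diol | CC(C)(C)[Si](C)(C)OCc1cc(O)c(OCc2ccccc2)c(OCc2ccccc2)c1O | intermediate
11 | {[3,4-bis(benzyloxy)-2,5-dimethoxyphenyl]methoxy}(tert-butyl)dimethylsilane | COc1cc(CO[Si](C)(C)C(C)(C)C)c(OC)c(OCc2ccccc2)c1OCc1ccccc1 | intermediate
12 | [3,4-bis(benzyloxy)-2,5-dimethoxyphenyl]methanol | COc1cc(CO)c(OC)c(OCc2ccccc2)c1OCc1ccccc1 | intermediate
13 | 3,4-bis(benzyloxy)-2,5-dimethoxybenzaldehyde | COc1cc(C=O)c(OC)c(OCc2ccccc2)c1OCc1ccccc1 | intermediate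
14 | 3,4-dihydroxy-2,5-dimethoxybenzaldehyde | COc1cc(C=O)c(OC)c(O)c1O | intermediate
15 | 4-(benzyloxy)-3-hydroxy-2,5-dimethoxybenzaldehyde | COc1cc(C=O)c(OC)c(O)c1OCc1ccccc1 | intermediate
16 | 4-(benzyloxy)-2,3,5-trimethoxybenzaldehyde | COc1cc(C=O)c(OC)c(OC)c1OCc1ccccc1 | intermediate
17 | 2,4,6-trihydroxyacetophenone | CC(=O)c1c(O)cc(O)cc1O | starting material
18 | 1-[2,4-bis(benzyloxy)-6-hydroxyphenyl]ethan-1-one | CC(=O)c1c(O)cc(OCc2ccccc2)cc1OCc1ccccc1 | intermediate
19 | 1-[2,4-bis(benzyloxy)-6-hydroxyphenyl]-3-[4-(benzyloxy)-2,3,5-trimethoxyphenyl]-3-hydroxypropan-1-one (racemic, formed in the flask) | COc1cc(C(O)CC(=O)c2c(O)cc(OCc3ccccc3)cc2OCc2ccccc2)c(OC)c(OC)c1OCc1ccccc1 | intermediate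
20 | (E)-1-[2,4-bis(benzyloxy)-6-hydroxyphenyl]-3-[4-(benzyloxy)-2,3,5-trimethoxyphenyl]prop-2-en-1-one | COc1cc(/C=C/C(=O)c2c(O)cc(OCc3ccccc3)cc2OCc2ccccc2)c(OC)c(OC)c1OCc1ccccc1 | intermediate
21 | 5,7-bis(benzyloxy)-2-[4-(benzyloxy)-2,3,5-trimethoxyphenyl]chroman-4-one (racemic, formed in the flask) | COc1cc(C2CC(=O)c3c(OCc4ccccc4)cc(OCc4ccccc4)cc3O2)c(OC)c(OC)c1OCc1ccccc1 | intermediate
22 | 5,7-bis(benzyloxy)-2-[4-(benzyloxy)-2,3,5-trimethoxyphenyl]-4H-chromen-4-one | COc1cc(-c2cc(=O)c3c(OCc4ccccc4)cc(OCc4ccccc4)cc3o2)c(OC)c(OC)c1OCc1ccccc1 | intermediate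
23 | 5,7,4'-trihydroxy-2',3',5'-trimethoxyflavone | COc1cc(-c2cc(=O)c3c(O)cc(O)cc3o2)c(OC)c(OC)c1O | target

**Count**

Total steps: 14. Longest linear sequence: 12 steps (steps 1, 3 to 10 and 12 to 14; the same length from 2-bromoallyl alcohol through step 2).

**Steps most likely to fail**

1. Step 4. The electron-rich hydroquinone may be oxidized by traces of air during isolation, and the ketene may be intercepted before it cyclizes. Fallback: setting out from 7, the thermolysis is followed by deliberate oxidation of the crude mixture (Ag2O, CH2Cl2) to the stable, chromatographable quinone 2,3-bis(benzyloxy)-5-[(tert-butyldimethylsilyloxy)methyl]cyclohexa-2,5-diene-1,4-dione F1. The quinone is then reduced with aqueous Na2S2O4, and the hydroquinone 10 so formed is methylated without exposure to air (MeI, K2CO3, degassed DMF), which returns to the route at 11.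

2. Step 3. The vinyllithium may rearrange by oxygen-to-carbon silyl shift or lose silanolate before it reaches the squarate, and over-addition to the second carbonyl may occur. Fallback: setting out from 3, the nucleophile is changed to the lithiated acrolein acetal. The known 2-bromoacrolein diethyl acetal, 2-bromo-3,3-diethoxyprop-1-ene (C=C(Br)C(OCC)OCC), with t-BuLi (2 equiv, THF, −78 °C) should give (3,3-diethoxyprop-1-en-2-yl)lithium F2, which carries no silyl group. Addition to 3 should give 2,3-bis(benzyloxy)-4-(3,3-diethoxyprop-1-en-2-yl)-4-hydroxycyclobut-2-en-1-one F3. Heating in degassed p-xylene should lead through the dienylketene (3Z)-2,3-bis(benzyloxy)-5-(diethoxymethyl)-4-hydroxyhexa-1,3,5-trien-1-one F4 and 2,3-bis(benzyloxy)-5-(diethoxymethyl)-4-hydroxycyclohexa-2,4-dien-1-one F5 to 2,3-bis(benzyloxy)-5-(diethoxymethyl)benzene-1,4-diol F6. Methylation (MeI, K2CO3, DMF) gives 1,2-bis(benzyloxy)-4-(diethoxymethyl)-3,6-dimethoxybenzene F7, and acetal hydrolysis (dilute HCl, THF) returns to the route at 13, with the aldehyde carbon already at the right oxidation level.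

3. Step 9. Discrimination between the two catechol hydroxyls may be insufficient, leading to alkylation at the 3-hydroxyl or to bis-benzylation. Fallback: setting out from 14, the order of alkylations is inverted by way of the dianion. With NaH (2.2 equiv) in DMSO the more nucleophilic 3-phenoxide, which is not conjugated with the formyl group, should be methylated by MeI (1.0 equiv) to give 4-hydroxy-2,3,5-trimethoxybenzaldehyde F8. Benzylation of its only phenol (BnBr, K2CO3, DMF) returns to the route at 16.

**Further compounds**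

F1 | step 4 | 2,3-bis(benzyloxy)-5-[(tert-butyldimethylsilyloxy)methyl]cyclohexa-2,5-diene-1,4-dione | O=C1C=C(CO[Si](C)(C)C(C)(C)C)C(=O)C(OCc2ccccc2)=C1OCc1ccccc1
F2 | step 3 | (3,3-diethoxyprop-1-en-2-yl)lithium | [Li]C(=C)C(OCC)OCC
F3 | step 3 | 2,3-bis(benzyloxy)-4-(3,3-diethoxyprop-1-en-2-yl)-4-hydroxycyclobut-2-en-1-one (racemic) | C=C(C(OCC)OCC)C1(O)C(=O)C(OCc2ccccc2)=C1OCc1ccccc1
F4 | step 3 | (3Z)-2,3-bis(benzyloxy)-5-(diethoxymethyl)-4-hydroxyhexa-1,3,5-trien-1-one | O=C=C(OCc1ccccc1)/C(OCc1ccccc1)=C(/O)C(=C)C(OCC)OCC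
F5 | step 3 | 2,3-bis(benzyloxy)-5-(diethoxymethyl)-4-hydroxycyclohexa-2,4-dien-1-one | O=C1CC(C(OCC)OCC)=C(O)C(OCc2ccccc2)=C1OCc1ccccc1
F6 | step 3 | 2,3-bis(benzyloxy)-5-(diethoxymethyl)benzene-1,4-diol | CCOC(OCC)c1cc(O)c(OCc2ccccc2)c(OCc2ccccc2)c1O
F7 | step 3 | 1,2-bis(benzyloxy)-4-(diethoxymethyl)-3,6-dimethoxybenzene | CCOC(OCC)c1cc(OC)c(OCc2ccccc2)c(OCc2ccccc2)c1OC
F8 | step 9 | 4-hydroxy-2,3,5-trimethoxybenzaldehyde | COc1cc(C=O)c(OC)c(OC)c1O
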